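**Retrosynthetic overview**
1. Target 17 comes from fluoride release of CO2H and 5‑OH out of the eight‑membered cyclic silyl ester 16. Compound 16 comes from ring‑closing metathesis of the C5–O–Si(iPr)2–O2C–CH=CH2 tether in 15, which fixes 2Z without a lactone stage.
2. The C4–OAc/C5–OH pair comes from C–O bond formation: SN2 acetolysis at the allylic carbon of cis‑vinyl epoxide 11. This puts acetate on O4 only and sets C4.
3. Compound 11 comes from γ‑chloroallylboration and closure of epoxy aldehyde 7, which forms C4–C5 and sets C5.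
4. Key step: 7 comes from furan 3 plus O2. C5=O, C8=O and the C6–O–C7 oxirane are all made in one C–O‑forming operation. Compound 3 comes from asymmetric transfer hydrogenation and acetylation of 2‑butyrylfuran, which sets C9.
5. Ring order: the trans‑oxirane C6–C7 is kept, the cis‑oxirane C4–C5 is opened one step later, and the eight‑membered silacycle is cleaved in the same flask.

Assumption: 1 (2‑butyrylfuran, a flavour chemical) is bought. The sense of induction of each chiral catalyst or reagent is assigned from its standard model, and both enantiomers of each are sold. Atom labels C1–C12 follow the target.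

**Step 1**
Reactants: 1 1-(furan-2-yl)butan-1-one
Product: 2 (1R)-1-(furan-2-yl)butan-1-ol
Conditions: RuCl[(R,R)-TsDPEN](p-cymene) (0.5 mol%), HCO2H/Et3N 5:2, 25 °C, 24 h
Reagents that add atoms: none
Why: Noyori asymmetric transfer hydrogenation, in which the furyl ring takes the aryl slot of the (R,R)-TsDPEN ruthenium hydride so that hydride reaches one carbonyl face only and sets C9 as R (2‑acylfurans typically give at least 95% ee).

**Step 2**
Reactants: 2 (1R)-1-(furan-2-yl)butan-1-ol
Product: 3 (1R)-1-(furan-2-yl)butyl acetate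
Conditions: Ac2O (1.3 equiv), Et3N (1.5 equiv), DMAP (5 mol%), CH2Cl2, 0 °C to rt
Reagents that add atoms: acetic anhydride, CC(=O)OC(C)=O
Why: DMAP‑catalysed O‑acylation that leaves the C9–O bond untouched, so the configuration is retained and a later Achmatowicz‑type ring expansion is blocked.

**Step 3 (key step)**
Reactants: 3 (1R)-1-(furan-2-yl)butyl acetate
Product: 7 (2S,3S,5R)-5-acetoxy-2,3-epoxy-4-oxooctanal, via furan endoperoxide 4 (not isolated), via Z-keto-enal 5 (not isolated), via E-keto-enal 6 (not isolated)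
Conditions: O2, white LED, tetraphenylporphyrin (0.2 mol%), CH2Cl2, −78 °C; argon purge, dark; then H2O (1 equiv), PhCO2H (10 mol%), (S)-2-{bis[3,5-bis(trifluoromethyl)phenyl](trimethylsilyloxy)methyl}pyrrolidine (10 mol%), −78 to 0 °C
Reagents that add atoms: dioxygen, O=O
Why: Proposed new method: [4+2] addition of singlet oxygen gives endoperoxide 4, whose known hydrolysis releases cis‑keto‑enal 5 and exactly one equivalent of H2O2; the secondary amine condenses only with the aldehyde, equilibrates 5 to 6 by reversible conjugate addition, and as the E‑iminium ion takes HOO– at C7 on the face left open by the CAr2(OTMS) group, after which enamine carbon C6 attacks the O–O bond and closes the trans‑oxirane (sets C6 and C7), so both atoms of O2 end up used, water is regenerated, and no external oxidant or reductant is needed; the closest known reactions are furan photooxygenation with reductive work‑up to enediones and the iminium‑catalysed (Jørgensen‑type) epoxidation of enals, 4‑oxo‑enoates included, with aqueous H2O2.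

**Step 4**
Reactants: 7 (2S,3S,5R)-5-acetoxy-2,3-epoxy-4-oxooctanal; 8 allyl chloride
Product: 11 (3R,4R,5R,6S,8R)-8-acetoxy-3,4:5,6-diepoxyundec-1-en-7-one, via chloroallylborane 9 (not isolated), via syn-chlorohydrin 10 (not isolated)
Conditions: 8 (2 equiv), (+)-Ipc2BOMe (1.5 equiv, (−)-α-pinene series), LiN(c-C6H11)2 (2 equiv), Et2O, −95 °C; BF3·OEt2 (2.5 equiv), then 7, −95 °C, 4 h; pH 7 buffer, 30% H2O2, MeOH, 0 °C; crude 10, DBU (1.2 equiv), CH2Cl2, 0 °C, 1 h
Reagents that add atoms: allyl chloride (8), C=CCCl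
Why: Brown–Oehlschlager γ‑chloroallylboration followed by halohydrin closure, in which the Z‑allylborane reacts through a chair Zimmerman–Traxler transition state (giving 4,5‑syn), the isopinocampheyl groups send it to the Re face of the aldehyde, which is also the Felkin face of a 2,3‑epoxy aldehyde (giving 5,6‑anti and setting C5), the ketone is inert at −95 °C, and brief DBU treatment closes O5 onto C4 with inversion to the cis‑vinyl epoxide without disturbing the C9 acetoxy ketone.

**Step 5**
Reactants: 11 (3R,4R,5R,6S,8R)-8-acetoxy-3,4:5,6-diepoxyundec-1-en-7-one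
Product: 12 (3S,4R,5R,6S,8R)-3,8-diacetoxy-5,6-epoxy-4-hydroxyundec-1-en-7-one
Conditions: AcOH (10 equiv), PPTS (10 mol%), CH2Cl2, 0 °C to rt
Reagents that add atoms: acetic acid, CC(=O)O
Why: Acid‑promoted SN2‑type opening of a vinyl epoxide by a carboxylic acid, where only the allylic C4–O bond is activated (the C6–C7 oxirane is deactivated by its acyl group and C5 is flanked by two C–O bonds), so acetate enters at C4 with inversion, turns the cis‑epoxide into the 4,5‑syn pair, sets C4 as S, and leaves O5 as the free hydroxyl.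

**Step 6**
Reactants: 12 (3S,4R,5R,6S,8R)-3,8-diacetoxy-5,6-epoxy-4-hydroxyundec-1-en-7-one; 13 acrylic acid
Product: 15 (acryloyloxy)diisopropylsilyl ether of 12, via chlorosilyl ether 14 (not isolated)
Conditions: iPr2SiCl2 (1.2 equiv), Et3N (1.3 equiv), DMAP (10 mol%), CH2Cl2, 0 °C; then 13 (1.5 equiv), Et3N (1.6 equiv), 0 °C; filter under argon, concentrate, use crude
Reagents that add atoms: dichlorodiisopropylsilane, CC(C)[Si](Cl)(Cl)C(C)C; acrylic acid (13), C=CC(=O)O
Why: Stepwise nucleophilic substitution at silicon (silyl ether, then silyl ester), in which the hindered dichlorosilane stops at monosubstitution with the only free hydroxyl, the remaining Si–Cl is taken by acrylate, and no stereocentre is touched.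

**Step 7**
Reactants: 15 (acryloyloxy)diisopropylsilyl ether of 12
Product: 17 (2Z,4S,5R,6R,7S,9R)-4,9-diacetoxy-6,7-epoxy-5-hydroxy-8-oxododec-2-enoic acid, via cyclic silyl ester 16 (not isolated)
Conditions: second-generation Hoveyda–Grubbs catalyst RuCl2(H2IMes)(=CH-C6H4-2-OiPr) (10 mol%), 1,4-benzoquinone (10 mol%), toluene (2 mM), 80 °C; then Et3N·3HF (3 equiv), THF, 0 °C, 1 h
Reagents that add atoms: none
Why: Proposed new method: the ruthenium alkylidene loads on the only electron‑neutral olefin (the vinyl group next to C4) and closes onto the tethered silyl acrylate; the resulting 1,3‑dioxa‑2‑silacyclooct‑5‑en‑4‑one can hold only a cis double bond, so 2Z is enforced, while the long Si–O bonds and the gem‑diisopropyl effect ease the eight‑membered closure; fluoride then cleaves the Si–O(acyl) and Si–O(alkyl) bonds together at 0 °C, freeing CO2H and 5‑OH under near‑neutral conditions that spare both acetates, the oxirane and the ketone and avoid any lactone hydrolysis; the closest known reactions are temporary silicon‑tethered ring‑closing metathesis of bis(alkoxy)silanes and ring‑closing metathesis of acrylates to 5,6‑dihydropyran‑2‑ones.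

**Compound list**

| No. | Name | SMILES | Role |
|---|---|---|---|
| 1 | 1-(furan-2-yl)butan-1-one | CCCC(=O)c1ccco1 | starting material |
| 2 | (1R)-1-(furan-2-yl)butan-1-ol | CCC[C@@H](O)c1ccco1 | intermediate |
| 3 | (1R)-1-(furan-2-yl)butyl acetate | CCC[C@@H](OC(C)=O)c1ccco1 | intermediate |
| 4 | (1R)-1-(2,3,7-trioxabicyclo[2.2.1]hept-5-en-1-yl)butyl acetate, both bridgehead diastereomers | CCC[C@@H](OC(C)=O)C12C=CC(OO1)O2 | intermediate |
| 5 | (2Z,5R)-5-acetoxy-4-oxooct-2-enal | CCC[C@@H](OC(C)=O)C(=O)/C=C\C=O | intermediate |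
| 6 | (2E,5R)-5-acetoxy-4-oxooct-2-enal | CCC[C@@H](OC(C)=O)C(=O)/C=C/C=O | intermediate |
| 7 | (2S,3S,5R)-5-acetoxy-2,3-epoxy-4-oxooctanal (trans-oxirane) | CCC[C@@H](OC(C)=O)C(=O)[C@H]1O[C@@H]1C=O | intermediate |
| 8 | allyl chloride | C=CCCl | starting material |
| 9 | (Z)-(3-chloroprop-2-en-1-yl)bis(isopinocampheyl)borane, (−)-α-pinene series | Cl/C=C\CB([C@H]1C[C@H]2C[C@@H]([C@@H]1C)C2(C)C)[C@H]1C[C@H]2C[C@@H]([C@@H]1C)C2(C)C | intermediate |
| 10 | (3S,4S,5R,6S,8R)-8-acetoxy-3-chloro-5,6-epoxy-4-hydroxyundec-1-en-7-one (3,4-syn, 4,5-anti) | CCC[C@@H](OC(C)=O)C(=O)[C@H]1O[C@@H]1[C@H](O)[C@H](C=C)Cl | intermediate |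
| 11 | (3R,4R,5R,6S,8R)-8-acetoxy-3,4:5,6-diepoxyundec-1-en-7-one (3,4-cis, 5,6-trans) | CCC[C@@H](OC(C)=O)C(=O)[C@H]1O[C@@H]1[C@@H]2O[C@@H]2C=C | intermediate |
| 12 | (3S,4R,5R,6S,8R)-3,8-diacetoxy-5,6-epoxy-4-hydroxyundec-1-en-7-one | CCC[C@@H](OC(C)=O)C(=O)[C@H]1O[C@@H]1[C@H](O)[C@H](C=C)OC(C)=O | intermediate |
| 13 | acrylic acid | C=CC(=O)O | starting material |
| 14 | chloro(diisopropyl)silyl ether of 12 (stereocentres as in 12) | CCC[C@@H](OC(C)=O)C(=O)[C@H]1O[C@@H]1[C@H](O[Si](Cl)(C(C)C)C(C)C)[C@H](C=C)OC(C)=O | intermediate |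
| 15 | (acryloyloxy)diisopropylsilyl ether of 12 (stereocentres as in 12) | CCC[C@@H](OC(C)=O)C(=O)[C@H]1O[C@@H]1[C@H](O[Si](C(C)C)(C(C)C)OC(=O)C=C)[C@H](C=C)OC(C)=O | intermediate |
| 16 | (5Z)-7-acetoxy-2,2-diisopropyl-1,3-dioxa-2-silacyclooct-5-en-4-one carrying at C8 the trans-3-[(2R)-2-acetoxypentanoyl]oxiran-2-yl group (stereocentres as in 12) | CCC[C@@H](OC(C)=O)C(=O)[C@H]1O[C@@H]1[C@@H]2O[Si](C(C)C)(C(C)C)OC(=O)/C=C\[C@@H]2OC(C)=O | intermediate |
| 17 | (2Z,4S,5R,6R,7S,9R)-4,9-diacetoxy-6,7-epoxy-5-hydroxy-8-oxododec-2-enoic acid | CCC[C@@H](OC(C)=O)C(=O)[C@H]1O[C@@H]1[C@H](O)[C@H](/C=C\C(=O)O)OC(C)=O | target |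

**Step count**
- Total step count: 7.
- Longest linear sequence: 7.

**Three steps most likely to fail**

**Step 3 (new).**
- Failure modes: the amine may deprotonate C5–H of 4 and collapse it to the hydroxybutenolide, or the single equivalent of peroxide may not carry the epoxidation to completion.
- The fallback sets out from 3 and comes back at 7, using two known reactions with external oxidants.
- Compound 3 is oxidised with NBS/NaHCO3 in aqueous acetone at −15 °C and isomerised with pyridine, and 6 is isolated.
- Compound 6 is then epoxidised with 35% aqueous H2O2 and the same (S)-diarylprolinol silyl ether in CH2Cl2.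
- This makes no compound outside the list (F0).

**Step 7 (new).**
- Failure modes: the eight‑membered closure may lose to dimerisation, or the silyl ester may hydrolyse first.
- The fallback sets out from 12 and comes back at 17, using olefination instead of metathesis.
- TESOTf/2,6‑lutidine at −78 °C gives the triethylsilyl ether of 12 F1.
- Ozonolysis (O3, CH2Cl2, −78 °C, then PPh3) gives the α‑acetoxy aldehyde F2.
- Ando Z‑selective Horner–Wadsworth–Emmons olefination follows, with 2‑(trimethylsilyl)ethyl [bis(2‑methylphenoxy)phosphoryl]acetate and NaH in THF at −78 °C. It gives the Z‑enoate 2‑(trimethylsilyl)ethyl ester F3.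
- TASF in wet DMF at 0 °C removes both silicon groups.

**Step 5.**
- Failure modes: SN2′ attack, partial loss of inversion, or O4‑to‑O5 acetyl shift.
- The fallback sets out from 11 and comes back at 12, delivering the acetate intramolecularly instead.
- Acid‑catalysed hydrolysis (H2O/THF, cat. HClO4, 0 °C) opens C4 with inversion to the syn‑diol F4.
- MeC(OMe)3/PPTS gives the cyclic orthoacetate F5.
- 80% aqueous AcOH at 0 °C collapses the hemiorthoester with release of the more acidic C5–OH, leaving the acetate on O4.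

**Further compounds**
F0 | step 3 | none | none
F1 | step 7 | triethylsilyl ether of 12 (stereocentres as in 12) | CCC[C@@H](OC(C)=O)C(=O)[C@H]1O[C@@H]1[C@H](O[Si](CC)(CC)CC)[C@H](C=C)OC(C)=O
F2 | step 7 | aldehyde from cleavage of the vinyl group of F1 (configuration unchanged) | CCC[C@@H](OC(C)=O)C(=O)[C@H]1O[C@@H]1[C@H](O[Si](CC)(CC)CC)[C@H](C=O)OC(C)=O
F3 | step 7 | 2-(trimethylsilyl)ethyl ester and 5-O-triethylsilyl ether of 17 | CCC[C@@H](OC(C)=O)C(=O)[C@H]1O[C@@H]1[C@H](O[Si](CC)(CC)CC)[C@H](/C=C\C(=O)OCC[Si](C)(C)C)OC(C)=O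
F4 | step 5 | (3S,4R,5R,6S,8R)-8-acetoxy-5,6-epoxy-3,4-dihydroxyundec-1-en-7-one | CCC[C@@H](OC(C)=O)C(=O)[C@H]1O[C@@H]1[C@H](O)[C@H](C=C)O
F5 | step 5 | 2-methoxy-2-methyl-1,3-dioxolane (cyclic orthoacetate) of F4, trans-4,5-disubstituted | CCC[C@@H](OC(C)=O)C(=O)[C@H]1O[C@@H]1[C@@H]2OC(C)(OC)O[C@H]2C=C
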